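Per litre, the nucleophile is charged entirely as protonated nucleophile, so the first step runs on what the acid balances let go.

- ash: electrophile 0.80 M; free base 1.50 equiv; protonated nucleophile 2.00 equiv; time 12 s
- elm: electrophile 0.80 M; free base 2.00 equiv; protonated nucleophile 2.00 equiv; time 12 s

    electrophile + nucleophile → acid set free + target (k1 = 0.16 L mol⁻¹ s⁻¹)
    target → over-reaction product (k2 = 0.018 s⁻¹)
    acid set free + free base ⇌ salt of the base (K3 = 110 L mol⁻¹, k3 = 1.1 L mol⁻¹ s⁻¹)
    nucleophile + acid set free ⇌ protonated nucleophile, settled at all times (K4 = 2600 L mol⁻¹)
    acid set free + free base ⇌ idle adduct, settled at all times (K5 = 2.6 L mol⁻¹)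

- part of the electrophile that has reacted at the end, ash
- part of the electrophile that has reacted at the end, elm
- what raising the equivalents of free base from its lowest to its highest value here does to the part of the electrophile that has reacted (changes below 5 percentage points count as none) (it falls / it rises / no change)

- what is said of acid set free includes idle adduct
- run time (ash): 12 s

In ash, with the other amounts as charged, the forward salt-forming step alone, its way back not counted, gives free acid set free a half-life of 0.53 s, shorter than the 5.4 s of nucleophile by the first step alone. So I assume that the salt of the base keeps pace, gaining two for each electrophile reacted; on that assumption c(nucleophile) equals c(acid set free) plus c(idle adduct). With the two fast balances, c(nucleophile) becomes the square root of c(protonated nucleophile) times (one plus 2.6 L mol⁻¹ times c(free base)) over 2600 L mol⁻¹. At charged amounts that is 0.0504 M in ash and 0.0564 M in elm: the buffered nucleophile level.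

Held steady, this level makes the electrophile pseudo-first-order, and integrating gives the part reacted as one minus exp(−0.16 L mol⁻¹ s⁻¹ × level × time). I commit to 9.22 % for ash and 10.3 % for elm. The gain of 1 percentage point is smaller than 5 points, so I expect no change.

The forecast stands higher than my figures, at 9.5 % and 10.5 % with no change, holding that “the slow salt-forming step merely keeps pace with the acid being released”.

The flask gives 9.24 % for ash and 10.5 % for elm, a rise of 1.3 points, so the answer is no change. At 12.0 s, c(nucleophile) reads 0.0494 M in ash and 0.0574 M in elm, beside my levels of 0.0504 M and 0.0564 M. Left until 20 s, ash at the same buffered level comes to 14.9 % by my integral, and that flask reads 14.6 %.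

The rate constants are assumed; the flask was simulated.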